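At the reading, 20 min after the start, the thing to look at first is whether target (crystals counted) stands above isomer of the product, so I began with what the opposite outcome would demand of the constants.

substrate 2.9 M; time 20 min

1. target and crystals together at 20 min, in percent of the substrate charged
2. concentration of target in solution at 20 min, in percent of saturation

    substrate ⇌ target (K1 = 7.3, k1 = 8.6 × 10⁻⁴ s⁻¹)
    substrate ⇌ isomer of the product (K2 = 57, k2 = 3.0 × 10⁻⁴ s⁻¹)
    target ⇌ isomer of the product (k3 = 0.0011 s⁻¹)
    crystals ⇌ target, rate k4*(cs4 - [target]) while solid is left; crystals form when [target] > cs4 (cs4 = 0.16 M, k4 = 0.0032 s⁻¹)

- what is said of target includes crystals
- crystals is a solid; its amount is given per volume of the solution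
- run time (flask): 20 min

Substrate leaves by two parallel first-order branches. With the back steps set aside, I reckoned 0.249 of the charge remaining and 0.557 of the charge going to target directly. Saturation was 0.0552 of the charge. Dissolved target lags its feed by 3.88 min, so I took its level from the substrate of that much earlier, which gave 0.106 at the reading, the return from the isomer left out. Integrating the balance of dissolved target, with crystallisation counted from the start, took the time course of its level out of the reckoning: the target lost to the isomer came to 0.256 of the target made, plus 0.212 from the solubility term, less that dissolved level. This gives the leak share, target lost to the isomer per target made, of 0.304.

In this reckoning the isomer drew level at a leak share of 0.326, and this flask stood just below that. So I committed to target ahead, y at 38.8% and sat above 192%.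

The forecast gave 41% and 210%, saying of the isomer that “dissolved target keeps draining into it”. Its y stands above mine.

The simulation gave 40.6% and 209%, and the leak share read from this flask, net of the return, was 0.255, below the tie I had reckoned. The relaxation half-life of substrate with dissolved target, both ways together, was 11.8 min, shorter than the 37.8 min of substrate with the isomer, each by its own step alone.

The flask charged with 1.2 M has saturation at 0.133 of its charge, and its leak share comes to 0.415, past the tie, so I expected the isomer ahead and y near 32.6%. That flask gave 35.2%, with isomer of the product at 38.5%.

The constants used here were chosen freely; what happens was integrated by code.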